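**Retrosynthetic overview**

1. Artelasticin 19 ⇐ 18 ⇐ 17 by two deprotections (MOM acetals, 2'-O-methyl); the whole carbon skeleton is present in 17.
2. The plan rests on ring B: a benzene with oxygen only at C2' and C4', bonded through C1' to C2 of the pyrone (ring C) beside the C3 prenyl group. It is cut at C1'–C2' and C5'–C6' into the C≡CH group on C2 of chromone 11 and the diene CH2=C(OSiMe3)–CH=C(OMe)2 (14).
3. 11 ⇐ aldehyde 10 ⇐ ester 8; ring C of 8 ⇐ α-prenyl ketone 5 + diethyl oxalate (Claisen condensation, cyclodehydration).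
4. 5 ⇐ 2,4,6-trihydroxyacetophenone 1 (ring A) by double nuclear prenylation, bis-MOM protection and side-chain prenylation; 14 ⇐ 1,1-dimethoxyethene.
5. Ring order: A (purchased) → C (steps 4 and 5) → B (step 11).

Key step: step 11

Remark on the chemistry: the target has no stereocentre and no stereogenic double bond, so nothing has to be controlled. Hemiketal 7 is carried as a diastereomer mixture because both of its centres vanish in step 5.

**Route**

Step 1
Reactants: 1 2,4,6-trihydroxyacetophenone; 2 prenyl bromide (2.2 equiv)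
Product: 3 1-[2,4,6-trihydroxy-3,5-bis(3-methylbut-2-en-1-yl)phenyl]ethan-1-one
Conditions: 10% aq. KOH, 0 °C → rt
Reagents that add atoms: none
Why: Phenoxide C-allylation of the phloroglucinol-type polyanion: in water the oxygens are solvated, so the allylic bromide is attacked by the two free ring carbons C3 and C5, the third position being blocked by the acetyl group.

Step 2
Reactants: 3 1-[2,4,6-trihydroxy-3,5-bis(3-methylbut-2-en-1-yl)phenyl]ethan-1-one
Product: 4 1-[2-hydroxy-4,6-bis(methoxymethoxy)-3,5-bis(3-methylbut-2-en-1-yl)phenyl]ethan-1-one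
Conditions: MOMCl (2.3 equiv), i-Pr2NEt, CH2Cl2, 0 °C → rt
Reagents that add atoms: chloromethyl methyl ether, COCCl
Why: Williamson-type O-alkylation (acetal formation) should take the 4-OH and one of the two equivalent ortho-OH groups, while the last OH is held in a hydrogen bond to the ketone and stays free for the later ring closure.

Step 3
Reactants: 4 1-[2-hydroxy-4,6-bis(methoxymethoxy)-3,5-bis(3-methylbut-2-en-1-yl)phenyl]ethan-1-one; 2 prenyl bromide (1.05 equiv)
Product: 5 1-[2-hydroxy-4,6-bis(methoxymethoxy)-3,5-bis(3-methylbut-2-en-1-yl)phenyl]-5-methylhex-4-en-1-one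
Conditions: LiN(SiMe3)2 (2.3 equiv), THF–DMPU, −78 °C; then 2, −78 → −20 °C; aq. NH4Cl
Reagents that add atoms: none
Why: Enolate alkylation: two equivalents of base give the phenoxide–enolate dianion, whose carbon terminus is by far the better nucleophile for the SN2 reaction with the allylic bromide, so the side chain should be extended by one prenyl unit without O-alkylation.

Step 4
Reactants: 5 1-[2-hydroxy-4,6-bis(methoxymethoxy)-3,5-bis(3-methylbut-2-en-1-yl)phenyl]-5-methylhex-4-en-1-one; 6 diethyl oxalate (2 equiv)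
Product: 7 ethyl 2-hydroxy-5,7-bis(methoxymethoxy)-3,6,8-tris(3-methylbut-2-en-1-yl)-4-oxochromane-2-carboxylate (racemic mixture of diastereomers)
Conditions: LiN(SiMe3)2 (3.2 equiv), THF, −78 °C; then 6, −78 → 0 °C; aq. NH4Cl
Reagents that add atoms: none
Why: Crossed Claisen condensation of the ketone enolate with the non-enolisable, highly electrophilic oxalate, driven by deprotonation of the tricarbonyl product; on protonation the phenol adds to the α-keto ester carbonyl and closes the six-membered hemiketal of ring C.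

Step 5
Reactants: 7 ethyl 2-hydroxy-5,7-bis(methoxymethoxy)-3,6,8-tris(3-methylbut-2-en-1-yl)-4-oxochromane-2-carboxylate
Product: 8 ethyl 5,7-bis(methoxymethoxy)-3,6,8-tris(3-methylbut-2-en-1-yl)-4-oxo-4H-chromene-2-carboxylate
Conditions: MsCl, Et3N, DMAP (cat.), CH2Cl2, 0 °C → rt
Reagents that add atoms: none
Why: Dehydration by sulfonylation of the hemiketal OH and E1cB elimination across C2–C3 (the C3–H is α to the C4 ketone) should give the pyrone without acid, so the MOM ethers and prenyl groups are not touched.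

Step 6
Reactants: 8 ethyl 5,7-bis(methoxymethoxy)-3,6,8-tris(3-methylbut-2-en-1-yl)-4-oxo-4H-chromene-2-carboxylate
Product: 9 2-(hydroxymethyl)-5,7-bis(methoxymethoxy)-3,6,8-tris(3-methylbut-2-en-1-yl)-4H-chromen-4-one
Conditions: NaBH4, EtOH–THF, 0 °C
Reagents that add atoms: none
Why: Chemoselective borohydride reduction: the 2-ester sits on an electron-poor, oxygen-bearing alkene and is reduced to the primary alcohol, whereas the C4 carbonyl is a vinylogous ester and is left alone, the usual behaviour of chromone-2-carboxylates.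

Step 7
Reactants: 9 2-(hydroxymethyl)-5,7-bis(methoxymethoxy)-3,6,8-tris(3-methylbut-2-en-1-yl)-4H-chromen-4-one
Product: 10 5,7-bis(methoxymethoxy)-3,6,8-tris(3-methylbut-2-en-1-yl)-4-oxo-4H-chromene-2-carbaldehyde
Conditions: Dess–Martin periodinane, pyridine, CH2Cl2, 0 °C → rt
Reagents that add atoms: none
Why: Dess–Martin oxidation of the primary allylic-type alcohol stops at the aldehyde and, buffered with pyridine, should affect neither the prenyl alkenes nor the acetals.

Step 8
Reactants: 10 5,7-bis(methoxymethoxy)-3,6,8-tris(3-methylbut-2-en-1-yl)-4-oxo-4H-chromene-2-carbaldehyde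
Product: 11 2-ethynyl-5,7-bis(methoxymethoxy)-3,6,8-tris(3-methylbut-2-en-1-yl)-4H-chromen-4-one
Conditions: dimethyl (1-diazo-2-oxopropyl)phosphonate, K2CO3, MeOH–THF, 0 °C → rt
Reagents that add atoms: dimethyl (1-diazo-2-oxopropyl)phosphonate, CC(=O)C(=[N+]=[N-])P(=O)(OC)OC
Why: Ohira–Bestmann variant of the Seyferth–Gilbert homologation: methanolysis of the reagent gives the dimethyl (diazomethyl)phosphonate anion, Horner–Wadsworth–Emmons olefination of the aldehyde gives a diazoalkene, and loss of N2 with a 1,2-hydrogen shift gives the terminal alkyne under mild base.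

Step 9
Reactants: 12 1,1-dimethoxyethene
Product: 13 4,4-dimethoxybut-3-en-2-one
Conditions: AcCl, Et3N, Et2O, 0 °C → rt
Reagents that add atoms: acetyl chloride, CC(Cl)=O
Why: C-acylation of the ketene acetal at its nucleophilic CH2 by the acid chloride, followed by loss of HCl from the oxocarbenium ion to triethylamine, should give the acyl ketene acetal, a stabilised push–pull alkene.

Step 10
Reactants: 13 4,4-dimethoxybut-3-en-2-one
Product: 14 1,1-dimethoxy-3-(trimethylsilyloxy)buta-1,3-diene
Conditions: LiN(i-Pr)2, THF, −78 °C; then Me3SiCl, −78 °C → rt; used freshly distilled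
Reagents that add atoms: chlorotrimethylsilane, C[Si](C)(C)Cl
Why: Silyl enol ether formation: the methyl group is the only enolisable position, so kinetic deprotonation and O-silylation should give the 2-silyloxydiene.

Step 11
Reactants: 11 2-ethynyl-5,7-bis(methoxymethoxy)-3,6,8-tris(3-methylbut-2-en-1-yl)-4H-chromen-4-one; 14 1,1-dimethoxy-3-(trimethylsilyloxy)buta-1,3-diene (4 equiv, added in two portions)
Product: 17 2-(4-hydroxy-2-methoxyphenyl)-5,7-bis(methoxymethoxy)-3,6,8-tris(3-methylbut-2-en-1-yl)-4H-chromen-4-one, via cyclohexa-1,4-diene cycloadduct 15 (not isolated), via aryl trimethylsilyl ether 16 (not isolated)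
Conditions: toluene, 110 °C, sealed tube; then AcOH–THF–H2O, rt
Reagents that add atoms: none
Why: A thermal, strongly asynchronous [4+2] cycloaddition joins the CH2 terminus of 14 (its most nucleophilic site, fed by the silyloxy group and the ketene acetal) to the terminal alkyne carbon of 11, the electrophilic end of the vinylogous ynone O=C4–C3=C2–C≡CH, and the ketene acetal carbon to the internal alkyne carbon, giving cyclohexa-1,4-diene 15. Ring B is thereby closed as a six-membered carbocycle by an intermolecular Diels–Alder reaction that forms C5'–C6' and C1'–C2' in one operation; a stepwise Mukaiyama–Michael addition followed by closure onto the oxocarbenium ion would end in the same ring. 1,4-Elimination of methanol from 15 aromatises it to silyl ether 16, and the aqueous acetic acid work-up hydrolyses the Si–O bond to the 4'-phenol of 17. The closest known reaction type is the Diels–Alder reaction of 1,1-dialkoxy-3-silyloxybutadienes with acetylenic ketones and esters, which gives resorcinol monoalkyl ethers after loss of alcohol. No stereocentre is formed. The step needs regioselectivity (methoxy at C2', hydroxyl at C4') and chemoselectivity: the first is secured by the matched polarisation of the two partners, the second because the electron-rich prenyl double bonds and the tetrasubstituted C2=C3 bond are not dienophiles for an electron-rich diene, while the linear alkyne is not shielded by the neighbouring C3 prenyl group.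

Step 12
Reactants: 17 2-(4-hydroxy-2-methoxyphenyl)-5,7-bis(methoxymethoxy)-3,6,8-tris(3-methylbut-2-en-1-yl)-4H-chromen-4-one
Product: 18 2-(2,4-dihydroxyphenyl)-5,7-bis(methoxymethoxy)-3,6,8-tris(3-methylbut-2-en-1-yl)-4H-chromen-4-one
Conditions: NaSEt (6 equiv), DMF, 120 °C; aq. NH4Cl
Reagents that add atoms: none
Why: SN2 O-demethylation by a soft thiolate: the 2'-oxygen is conjugated with the chromone carbonyl and is therefore a fair leaving group, while the MOM acetals, the prenyl groups and the pyrone are expected to withstand the non-acidic medium (any MOM loss would be harmless before step 13).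

Step 13
Reactants: 18 2-(2,4-dihydroxyphenyl)-5,7-bis(methoxymethoxy)-3,6,8-tris(3-methylbut-2-en-1-yl)-4H-chromen-4-one
Product: 19 artelasticin, 2-(2,4-dihydroxyphenyl)-5,7-dihydroxy-3,6,8-tris(3-methylbut-2-en-1-yl)-4H-chromen-4-one
Conditions: 3 M aq. HCl, MeOH, 40 °C
Reagents that add atoms: none
Why: Acid-catalysed transacetalisation (MOM cleavage through the oxocarbenium ion, trapped by methanol) under mild conditions that ortho-prenyl phenols are expected to tolerate without cyclising to chromans.

**Compound list**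

1 | 2,4,6-trihydroxyacetophenone | CC(=O)c1c(O)cc(O)cc1O | starting material
2 | prenyl bromide (1-bromo-3-methylbut-2-ene) | CC(C)=CCBr | starting material
3 | 1-[2,4,6-trihydroxy-3,5-bis(3-methylbut-2-en-1-yl)phenyl]ethan-1-one | CC(=O)c1c(O)c(CC=C(C)C)c(O)c(CC=C(C)C)c1O | intermediate
4 | 1-[2-hydroxy-4,6-bis(methoxymethoxy)-3,5-bis(3-methylbut-2-en-1-yl)phenyl]ethan-1-one | CC(=O)c1c(O)c(CC=C(C)C)c(OCOC)c(CC=C(C)C)c1OCOC | intermediate
5 | 1-[2-hydroxy-4,6-bis(methoxymethoxy)-3,5-bis(3-methylbut-2-en-1-yl)phenyl]-5-methylhex-4-en-1-one | CC(C)=CCCC(=O)c1c(O)c(CC=C(C)C)c(OCOC)c(CC=C(C)C)c1OCOC | intermediate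
6 | diethyl oxalate | CCOC(=O)C(=O)OCC | starting material
7 | ethyl 2-hydroxy-5,7-bis(methoxymethoxy)-3,6,8-tris(3-methylbut-2-en-1-yl)-4-oxochromane-2-carboxylate (racemic, mixture of diastereomers at C2 and C3) | CCOC(=O)C1(O)Oc2c(CC=C(C)C)c(OCOC)c(CC=C(C)C)c(OCOC)c2C(=O)C1CC=C(C)C | intermediate
8 | ethyl 5,7-bis(methoxymethoxy)-3,6,8-tris(3-methylbut-2-en-1-yl)-4-oxo-4H-chromene-2-carboxylate | CCOC(=O)c1oc2c(CC=C(C)C)c(OCOC)c(CC=C(C)C)c(OCOC)c2c(=O)c1CC=C(C)C | intermediate
9 | 2-(hydroxymethyl)-5,7-bis(methoxymethoxy)-3,6,8-tris(3-methylbut-2-en-1-yl)-4H-chromen-4-one | OCc1oc2c(CC=C(C)C)c(OCOC)c(CC=C(C)C)c(OCOC)c2c(=O)c1CC=C(C)C | intermediate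
10 | 5,7-bis(methoxymethoxy)-3,6,8-tris(3-methylbut-2-en-1-yl)-4-oxo-4H-chromene-2-carbaldehyde | O=Cc1oc2c(CC=C(C)C)c(OCOC)c(CC=C(C)C)c(OCOC)c2c(=O)c1CC=C(C)C | intermediate
11 | 2-ethynyl-5,7-bis(methoxymethoxy)-3,6,8-tris(3-methylbut-2-en-1-yl)-4H-chromen-4-one | CC(C)=CCc1c(OCOC)c(CC=C(C)C)c2oc(C#C)c(CC=C(C)C)c(=O)c2c1OCOC | intermediate
12 | 1,1-dimethoxyethene | C=C(OC)OC | starting material
13 | 4,4-dimethoxybut-3-en-2-one | CC(=O)C=C(OC)OC | intermediate
14 | 1,1-dimethoxy-3-(trimethylsilyloxy)buta-1,3-diene | COC(OC)=CC(=C)O[Si](C)(C)C | intermediate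
15 | 2-[6,6-dimethoxy-4-(trimethylsilyloxy)cyclohexa-1,4-dien-1-yl]-5,7-bis(methoxymethoxy)-3,6,8-tris(3-methylbut-2-en-1-yl)-4H-chromen-4-one | CC(C)=CCc1c(OCOC)c(CC=C(C)C)c2oc(C3=CCC(O[Si](C)(C)C)=CC3(OC)OC)c(CC=C(C)C)c(=O)c2c1OCOC | intermediate
16 | 2-[2-methoxy-4-(trimethylsilyloxy)phenyl]-5,7-bis(methoxymethoxy)-3,6,8-tris(3-methylbut-2-en-1-yl)-4H-chromen-4-one | CC(C)=CCc1c(OCOC)c(CC=C(C)C)c2oc(-c3ccc(O[Si](C)(C)C)cc3OC)c(CC=C(C)C)c(=O)c2c1OCOC | intermediate
17 | 2-(4-hydroxy-2-methoxyphenyl)-5,7-bis(methoxymethoxy)-3,6,8-tris(3-methylbut-2-en-1-yl)-4H-chromen-4-one | CC(C)=CCc1c(OCOC)c(CC=C(C)C)c2oc(-c3ccc(O)cc3OC)c(CC=C(C)C)c(=O)c2c1OCOC | intermediate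
18 | 2-(2,4-dihydroxyphenyl)-5,7-bis(methoxymethoxy)-3,6,8-tris(3-methylbut-2-en-1-yl)-4H-chromen-4-one | CC(C)=CCc1c(OCOC)c(CC=C(C)C)c2oc(-c3ccc(O)cc3O)c(CC=C(C)C)c(=O)c2c1OCOC | intermediate
19 | artelasticin, 2-(2,4-dihydroxyphenyl)-5,7-dihydroxy-3,6,8-tris(3-methylbut-2-en-1-yl)-4H-chromen-4-one | CC(C)=CCc1c(O)c(CC=C(C)C)c2oc(-c3ccc(O)cc3O)c(CC=C(C)C)c(=O)c2c1O | target

**Step count and risks**

Total step count: 13. Longest linear sequence: 11 steps (steps 1–8, 11, 12, 13); steps 9 and 10 form the side branch to diene 14.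

Steps most likely to fail:

Step 11 (ring B cycloaddition). The alkyne is activated only through the vinylogous carbonyl, so cycloaddition may be slower than thermal desilylation and decomposition of the ketene acetal diene. Bond formation may also start from C2 of the diene and end in open-chain Michael adducts or the reversed orientation. The fallback gives up the cycloaddition and brings ring B in preformed by Baker–Venkataraman chemistry. It sets out from 5. The free phenol is acylated with 2,4-bis(allyloxy)benzoyl chloride F1 (pyridine, DMAP, CH2Cl2) to give 2-(5-methylhex-4-enoyl)-3,5-bis(methoxymethoxy)-4,6-bis(3-methylbut-2-en-1-yl)phenyl 2,4-bis(allyloxy)benzoate F2. KOtBu in THF then shifts the aroyl group from oxygen to the α-carbon and should give 1-[2,4-bis(allyloxy)phenyl]-3-[2-hydroxy-4,6-bis(methoxymethoxy)-3,5-bis(3-methylbut-2-en-1-yl)phenyl]-2-(3-methylbut-2-en-1-yl)propane-1,3-dione F3. HCl in MeOH at 50 °C closes and dehydrates ring C with loss of both MOM groups; the allyl ethers keep the ring B oxygens from competing in the closure, and the product is 2-[2,4-bis(allyloxy)phenyl]-5,7-dihydroxy-3,6,8-tris(3-methylbut-2-en-1-yl)-4H-chromen-4-one F4. Pd(PPh3)4 with morpholine in THF removes the two O-allyl groups without touching the C-prenyl groups, and the route is rejoined at 19.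

Step 12 (thiolate demethylation). The 4'-phenoxide makes ring B electron-rich, so SN2 attack at the methyl group may be slow. Prolonged heating would then let thiolate attack the MOM acetal carbons or add at C2 and open ring C. The fallback avoids the methyl ether altogether and sets out from 11. The cycloaddition is run with the mixed ketene acetal 1-methoxy-1,3-bis(trimethylsilyloxy)buta-1,3-diene F5 (toluene, 110 °C) to give 2-[6-methoxy-4,6-bis(trimethylsilyloxy)cyclohexa-1,4-dien-1-yl]-5,7-bis(methoxymethoxy)-3,6,8-tris(3-methylbut-2-en-1-yl)-4H-chromen-4-one F6. On a desilylating work-up (AcOH–THF–H2O) the silyl methyl ketal should collapse with loss of methanol to the keto tautomer of the phenol, which aromatises, so that both ring B oxygens emerge as free hydroxyls. The route is rejoined at 18.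

Step 8 (alkyne formation). Methanol or methoxide may add to the newly formed electron-poor alkyne or attack C2 and open the pyrone, and hemiacetal formation may hold back the aldehyde. The fallback replaces the diazophosphonate homologation by olefination and elimination in aprotic media and sets out from 10. Stork–Zhao olefination with (iodomethyl)triphenylphosphonium iodide and NaN(SiMe3)2 (THF, −78 °C) should give (Z)-2-(2-iodoethenyl)-5,7-bis(methoxymethoxy)-3,6,8-tris(3-methylbut-2-en-1-yl)-4H-chromen-4-one F7. Anti-elimination of HI with Bu4NF in DMF (rt → 60 °C) then returns the route to 11.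

**Further compounds**

F1 | step 11 | 2,4-bis(allyloxy)benzoyl chloride | C=CCOc1ccc(C(=O)Cl)c(OCC=C)c1
F2 | step 11 | 2-(5-methylhex-4-enoyl)-3,5-bis(methoxymethoxy)-4,6-bis(3-methylbut-2-en-1-yl)phenyl 2,4-bis(allyloxy)benzoate | CC(C)=CCCC(=O)c1c(OC(=O)c2ccc(OCC=C)cc2OCC=C)c(CC=C(C)C)c(OCOC)c(CC=C(C)C)c1OCOC
F3 | step 11 | 1-[2,4-bis(allyloxy)phenyl]-3-[2-hydroxy-4,6-bis(methoxymethoxy)-3,5-bis(3-methylbut-2-en-1-yl)phenyl]-2-(3-methylbut-2-en-1-yl)propane-1,3-dione (racemic) | CC(C)=CCC(C(=O)c1ccc(OCC=C)cc1OCC=C)C(=O)c1c(O)c(CC=C(C)C)c(OCOC)c(CC=C(C)C)c1OCOC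
F4 | step 11 | 2-[2,4-bis(allyloxy)phenyl]-5,7-dihydroxy-3,6,8-tris(3-methylbut-2-en-1-yl)-4H-chromen-4-one | CC(C)=CCc1c(O)c(CC=C(C)C)c2oc(-c3ccc(OCC=C)cc3OCC=C)c(CC=C(C)C)c(=O)c2c1O
F5 | step 12 | 1-methoxy-1,3-bis(trimethylsilyloxy)buta-1,3-diene (geometry at C1=C2 immaterial) | COC(O[Si](C)(C)C)=CC(=C)O[Si](C)(C)C
F6 | step 12 | 2-[6-methoxy-4,6-bis(trimethylsilyloxy)cyclohexa-1,4-dien-1-yl]-5,7-bis(methoxymethoxy)-3,6,8-tris(3-methylbut-2-en-1-yl)-4H-chromen-4-one (racemic) | CC(C)=CCc1c(OCOC)c(CC=C(C)C)c2oc(C3=CCC(O[Si](C)(C)C)=CC3(OC)O[Si](C)(C)C)c(CC=C(C)C)c(=O)c2c1OCOC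
F7 | step 8 | (Z)-2-(2-iodoethenyl)-5,7-bis(methoxymethoxy)-3,6,8-tris(3-methylbut-2-en-1-yl)-4H-chromen-4-one | I/C=C\c1oc2c(CC=C(C)C)c(OCOC)c(CC=C(C)C)c(OCOC)c2c(=O)c1CC=C(C)C
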